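**Plan**

- Lettering: ring A (C1 OH, C2 O-aryl, C4 CH2), ring B (C1 O, C4 CH2), ring C (C1 CH2, C2 O-aryl, C3 OH), ring D (C1 O, C3 CH2). Ethers A–O–B and C–O–D, ethano bridges B–C and D–A. The target has no stereocentre.
- Cuts, in retrosynthetic order: both O–CH3 bonds; the ring D C3–CH2 bond of the D–A bridge, which opens the 18-membered ring; the ring C C2–O–ring D ether; then ring C C1–CH2 and ring C C2–O together; last the A–O–B ether and the ring A vinyl C=C.
- Enabling feature: ring C carries alkyl at C1, oxygen at C2 and oxygen at C3 in a row. A carbon nucleophile and an oxygen electrophile added across 3-methoxybenzyne give exactly this pattern, with the C3 methoxy group directing both.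
- Forward order: A–O–B diaryl ether, then styrene and 2-arylethyl Grignard reagent, ring C grafted by aryne carbomagnesiation and oxidation, ring D attached by O-arylation, one ring closure by hydroboration and B-alkyl Suzuki coupling, double demethylation.
- Stereochemistry: none to set. The selectivity questions are regiochemical (aryne addition, iodide over bromide, anti-Markovnikov hydroboration).

Key step: step 7

Remark: the 2-arylethyl Grignard reagent made in step 6 is handled as a titrated THF solution and is counted as a compound of the route.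

**Route**

Step 1
Reactants: 1 2-(4-bromophenyl)ethanol
Product: 2 [2-(4-bromophenyl)ethoxy]tri(propan-2-yl)silane
Conditions: TIPSCl, imidazole, DMF, rt
Reagents that add atoms: chlorotri(propan-2-yl)silane, CC(C)[Si](Cl)(C(C)C)C(C)C
Why: Imidazole-promoted silylation of the primary alcohol (silyl ether protection) is routine, and the bulky triisopropylsilyl group is chosen because it withstands the hot carbonate base of step 2.

Step 2
Reactants: 2 [2-(4-bromophenyl)ethoxy]tri(propan-2-yl)silane, 3 isovanillin (3-hydroxy-4-methoxybenzaldehyde)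
Product: 4 4-methoxy-3-(4-{2-[tri(propan-2-yl)silyloxy]ethyl}phenoxy)benzaldehyde
Conditions: CuI (10 mol %), N,N-dimethylglycine hydrochloride (30 mol %), Cs2CO3, 1,4-dioxane, 100 °C
Reagents that add atoms: none
Why: Ullmann-type copper-catalysed diaryl ether synthesis with an amino acid ligand couples phenols with unactivated aryl bromides at this temperature, and the non-enolisable aldehyde and the silyl ether are inert to Cs2CO3 in dioxane.

Step 3
Reactants: 4 4-methoxy-3-(4-{2-[tri(propan-2-yl)silyloxy]ethyl}phenoxy)benzaldehyde
Product: 5 {2-[4-(2-methoxy-5-vinylphenoxy)phenyl]ethoxy}tri(propan-2-yl)silane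
Conditions: Ph3PCH3Br, KOtBu, THF, 0 °C → rt
Reagents that add atoms: methyltriphenylphosphonium bromide, C[P+](c1ccccc1)(c1ccccc1)c1ccccc1.[Br-]
Why: Wittig methylenation with the non-stabilised ylide converts the aryl aldehyde into the styrene without affecting the aryl or silyl ethers.

Step 4
Reactants: 5 {2-[4-(2-methoxy-5-vinylphenoxy)phenyl]ethoxy}tri(propan-2-yl)silane
Product: 6 2-[4-(2-methoxy-5-vinylphenoxy)phenyl]ethanol
Conditions: TBAF, THF, rt
Reagents that add atoms: none
Why: Fluoride-induced desilylation frees the primary alcohol, and the styrene and the aryl ethers do not react with fluoride.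

Step 5
Reactants: 6 2-[4-(2-methoxy-5-vinylphenoxy)phenyl]ethanol
Product: 7 2-[4-(2-bromoethyl)phenoxy]-1-methoxy-4-vinylbenzene
Conditions: CBr4, PPh3, CH2Cl2, 0 °C
Reagents that add atoms: carbon tetrabromide, BrC(Br)(Br)Br
Why: The Appel reaction converts the primary alcohol into the bromide under neutral conditions at low temperature, which avoids elimination of the 2-arylethyl unit and addition to the styrene.

Step 6
Reactants: 7 2-[4-(2-bromoethyl)phenoxy]-1-methoxy-4-vinylbenzene
Product: 8 2-[4-(2-methoxy-5-vinylphenoxy)phenyl]ethylmagnesium bromide (THF solution)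
Conditions: Mg turnings (I2 cat.), THF, rt → 45 °C
Reagents that add atoms: magnesium, [Mg]
Why: Oxidative insertion of magnesium into a primary alkyl bromide (Grignard formation) is standard for 2-arylethyl bromides, and neither the aryl ethers nor the unactivated styrene react with the reagent.

Step 7
Reactants: 8 2-[4-(2-methoxy-5-vinylphenoxy)phenyl]ethylmagnesium bromide, 9 2-bromo-3-fluoroanisole
Product: 14 2-methoxy-6-{2-[4-(2-methoxy-5-vinylphenoxy)phenyl]ethyl}phenol, via arylmagnesium chloride 10 (not isolated), via 3-methoxybenzyne 11 (not isolated), via arylmagnesium bromide adduct 12 (not isolated), via dimethyl arylboronate 13 (not isolated)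
Conditions: 9, iPrMgCl·LiCl, THF, −20 °C; this solution added slowly to 8 (1.5 equiv) in THF at 60 °C; then B(OMe)3, −78 °C → rt; then aq NaOH, 30% H2O2, 0 °C → rt
Reagents that add atoms: hydrogen peroxide, OO
Why: Bromine–magnesium exchange on 9 gives arylmagnesium 10, which should persist at −20 °C and, once fed into warm THF, lose MgClF to form 3-methoxybenzyne 11. The methoxy group beside the triple bond withdraws inductively and distorts the aryne so that the remote aryne carbon is the electrophilic one; the alkyl carbon of 8 therefore bonds there (ring C C1) and magnesium ends up at C2, ortho to and chelated by OMe, as 12. Trimethyl borate converts this C–Mg bond into boronate 13, and alkaline hydrogen peroxide then causes the 1,2-shift of the aryl group from boron to oxygen, so the hydroxyl appears exactly where magnesium was. The closest known reaction type is the addition of Grignard reagents to arynes generated from ortho-halophenylmagnesium halides with electrophilic trapping of the new arylmagnesium, combined with the borate–peroxide phenol synthesis. No ring closes and no stereocentre forms. The step needs regioselectivity, secured by the methoxy group, and chemoselectivity for 8 over 10 as the nucleophile, secured by slow inverse addition of 10 into an excess of the more nucleophilic primary alkyl reagent, whose unreacted part the oxidation returns as alcohol 6; the styrene is inert to the organomagnesium species and to basic peroxide.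

Step 8
Reactants: 14 2-methoxy-6-{2-[4-(2-methoxy-5-vinylphenoxy)phenyl]ethyl}phenol, 15 1-bromo-3-iodobenzene
Product: 16 2-(3-bromophenoxy)-1-methoxy-3-{2-[4-(2-methoxy-5-vinylphenoxy)phenyl]ethyl}benzene
Conditions: 15 (3 equiv), CuI (10 mol %), picolinic acid (20 mol %), K3PO4, DMSO, 80 °C
Reagents that add atoms: none
Why: Ullmann-type O-arylation with the CuI–picolinic acid system is known to couple 2,6-disubstituted phenols, and at 80 °C copper activates the C–I bond of 15 much faster than its C–Br bond, so the bromide is kept for the ring closure.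

Step 9
Reactants: 16 2-(3-bromophenoxy)-1-methoxy-3-{2-[4-(2-methoxy-5-vinylphenoxy)phenyl]ethyl}benzene
Product: 18 marchantin C di-O-methyl ether, via B-alkyl-9-BBN borane 17 (not isolated)
Conditions: 9-BBN, THF, rt → 50 °C; then syringe-pump addition to Pd(dppf)Cl2 (15 mol %), AsPh3, Cs2CO3, DMF/THF/H2O, 70 °C, high dilution
Reagents that add atoms: none
Why: Anti-Markovnikov hydroboration of the styrene with 9-BBN followed by intramolecular B-alkyl Suzuki–Miyaura coupling with the ring D bromide under high dilution forms the sp3–sp2 bond that closes the 18-membered ring, a macrocyclisation mode with good precedent.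

Step 10
Reactants: 18 marchantin C di-O-methyl ether
Product: 19 marchantin C
Conditions: BBr3, CH2Cl2, −78 °C → rt; aqueous work-up
Reagents that add atoms: none
Why: Lewis acid demethylation with BBr3 cleaves both aryl methyl ethers by bromide attack on the methyl groups of the boron–ether complexes, while the diaryl ethers and the bibenzyl bridges are unaffected.

**Compound list**

1 | 2-(4-bromophenyl)ethanol | OCCc1ccc(Br)cc1 | starting material
2 | [2-(4-bromophenyl)ethoxy]tri(propan-2-yl)silane | CC(C)[Si](OCCc1ccc(Br)cc1)(C(C)C)C(C)C | intermediate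
3 | isovanillin (3-hydroxy-4-methoxybenzaldehyde) | COc1ccc(C=O)cc1O | starting material
4 | 4-methoxy-3-(4-{2-[tri(propan-2-yl)silyloxy]ethyl}phenoxy)benzaldehyde | COc1ccc(C=O)cc1Oc1ccc(CCO[Si](C(C)C)(C(C)C)C(C)C)cc1 | intermediate
5 | {2-[4-(2-methoxy-5-vinylphenoxy)phenyl]ethoxy}tri(propan-2-yl)silane | COc1ccc(C=C)cc1Oc1ccc(CCO[Si](C(C)C)(C(C)C)C(C)C)cc1 | intermediate
6 | 2-[4-(2-methoxy-5-vinylphenoxy)phenyl]ethanol | COc1ccc(C=C)cc1Oc1ccc(CCO)cc1 | intermediate
7 | 2-[4-(2-bromoethyl)phenoxy]-1-methoxy-4-vinylbenzene | COc1ccc(C=C)cc1Oc1ccc(CCBr)cc1 | intermediate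
8 | 2-[4-(2-methoxy-5-vinylphenoxy)phenyl]ethylmagnesium bromide | Br[Mg]CCc1ccc(Oc2cc(C=C)ccc2OC)cc1 | intermediate
9 | 2-bromo-3-fluoroanisole | COc1cccc(F)c1Br | starting material
10 | 2-fluoro-6-methoxyphenylmagnesium chloride | COc1cccc(F)c1[Mg]Cl | intermediate
11 | 3-methoxybenzyne | COC1=CC=CC#C1 | intermediate
12 | 2-methoxy-6-{2-[4-(2-methoxy-5-vinylphenoxy)phenyl]ethyl}phenylmagnesium bromide | COc1cccc(CCc2ccc(Oc3cc(C=C)ccc3OC)cc2)c1[Mg]Br | intermediate
13 | dimethyl (2-methoxy-6-{2-[4-(2-methoxy-5-vinylphenoxy)phenyl]ethyl}phenyl)boronate | COB(OC)c1c(OC)cccc1CCc1ccc(Oc2cc(C=C)ccc2OC)cc1 | intermediate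
14 | 2-methoxy-6-{2-[4-(2-methoxy-5-vinylphenoxy)phenyl]ethyl}phenol | COc1cccc(CCc2ccc(Oc3cc(C=C)ccc3OC)cc2)c1O | intermediate
15 | 1-bromo-3-iodobenzene | Brc1cccc(I)c1 | starting material
16 | 2-(3-bromophenoxy)-1-methoxy-3-{2-[4-(2-methoxy-5-vinylphenoxy)phenyl]ethyl}benzene | COc1cccc(CCc2ccc(Oc3cc(C=C)ccc3OC)cc2)c1Oc1cccc(Br)c1 | intermediate
17 | 9-{2-[3-(4-{2-[2-(3-bromophenoxy)-3-methoxyphenyl]ethyl}phenoxy)-4-methoxyphenyl]ethyl}-9-borabicyclo[3.3.1]nonane | COc1cccc(CCc2ccc(Oc3cc(CCB4C5CCCC4CCC5)ccc3OC)cc2)c1Oc1cccc(Br)c1 | intermediate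
18 | marchantin C di-O-methyl ether (18-membered macrocycle, OMe at ring A C1 and ring C C3) | COc1ccc2cc1Oc1ccc(cc1)CCc1cccc(OC)c1Oc1cccc(c1)CC2 | intermediate
19 | marchantin C | Oc1ccc2cc1Oc1ccc(cc1)CCc1cccc(O)c1Oc1cccc(c1)CC2 | target

**Count**

Total steps: 10. Longest linear sequence: 10 steps (1 to 19); isovanillin, 2-bromo-3-fluoroanisole and 1-bromo-3-iodobenzene enter as purchased.

**Steps most likely to fail, with fallbacks**

Step 7. Arylmagnesium 10 or adduct 12 may add to the aryne in competition with 8 and give biaryls. The loss of MgClF may be sluggish, or the aryne may be intercepted by the styrene. The fallback replaces the aryne assembly by an sp3–sp2 cross-coupling and sets out from bromide 7. Zinc dust with LiCl in THF at 50 °C should give {2-[4-(2-methoxy-5-vinylphenoxy)phenyl]ethyl}zinc bromide F1. Commercial 2-bromo-6-methoxyphenol is protected with chloromethyl methyl ether and iPr2NEt in CH2Cl2 to give 1-bromo-3-methoxy-2-(methoxymethoxy)benzene F2. Negishi coupling of F1 with F2 (Pd(OAc)2, SPhos, THF, rt → 50 °C) should give 1-methoxy-2-(methoxymethoxy)-3-{2-[4-(2-methoxy-5-vinylphenoxy)phenyl]ethyl}benzene F3. Brief treatment with HCl in methanol removes the acetal, and the route is rejoined at phenol 14.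

Step 9. Intermolecular coupling may outrun ring closure and give oligomers, or the alkylborane may undergo protodeboronation or β-hydride elimination before transmetalation. The fallback closes the ring by olefin metathesis and sets out from 16. Stille coupling with Bu3SnCH=CH2 (Pd(PPh3)4, toluene, 100 °C) should give 1-methoxy-2-(3-vinylphenoxy)-3-{2-[4-(2-methoxy-5-vinylphenoxy)phenyl]ethyl}benzene F4. Ring-closing metathesis with second-generation Grubbs catalyst in dilute CH2Cl2 at reflux should give the macrocyclic stilbene 7',8'-didehydromarchantin C di-O-methyl ether F5. It is drawn as the E isomer, and a Z isomer would serve equally. Hydrogenation (H2, Pd/C, EtOAc) saturates the stilbene, and the route is rejoined at 18.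

Step 8. Coupling at the doubly ortho-substituted phenoxide may be slow, and the bromide of the product may then be activated and consumed in oligomeric ether formation. The fallback is a metal-free arylation with a hypervalent iodine reagent and sets out from 15. Oxidation with mCPBA and TsOH·H2O in acetonitrile, followed by 1,3,5-trimethoxybenzene in the same pot, should give (3-bromophenyl)(2,4,6-trimethoxyphenyl)iodonium 4-methylbenzenesulfonate F6. Phenol 14 is deprotonated with KOtBu in THF and treated with F6 at rt → 40 °C. The electron-rich trimethoxyphenyl group stays on iodine, the 3-bromophenyl group is transferred, and the route is rejoined at 16.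

**Further compounds**

F1 | step 7 | {2-[4-(2-methoxy-5-vinylphenoxy)phenyl]ethyl}zinc bromide | Br[Zn]CCc1ccc(Oc2cc(C=C)ccc2OC)cc1
F2 | step 7 | 1-bromo-3-methoxy-2-(methoxymethoxy)benzene | COCOc1c(Br)cccc1OC
F3 | step 7 | 1-methoxy-2-(methoxymethoxy)-3-{2-[4-(2-methoxy-5-vinylphenoxy)phenyl]ethyl}benzene | COCOc1c(OC)cccc1CCc1ccc(Oc2cc(C=C)ccc2OC)cc1
F4 | step 9 | 1-methoxy-2-(3-vinylphenoxy)-3-{2-[4-(2-methoxy-5-vinylphenoxy)phenyl]ethyl}benzene | COc1cccc(CCc2ccc(Oc3cc(C=C)ccc3OC)cc2)c1Oc1cccc(C=C)c1
F5 | step 9 | (E)-7',8'-didehydromarchantin C di-O-methyl ether (macrocyclic stilbene) | COc1ccc2cc1Oc1ccc(cc1)CCc1cccc(OC)c1Oc1cccc(c1)/C=C/2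
F6 | step 8 | (3-bromophenyl)(2,4,6-trimethoxyphenyl)iodonium 4-methylbenzenesulfonate | COc1cc(OC)c([I+]c2cccc(Br)c2)c(OC)c1.Cc1ccc(cc1)S([O-])(=O)=O
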